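**Retrosynthetic overview** (numbers follow the forward route)
- 8 ⇒ 7: the oxirane, the only ring made, is closed last by enantioselective oxygen-atom transfer from an iron-oxo species to the 8,9-olefin of the fully acylated 10-acetoxy-8,9-dehydrothymol, as in the presumed biogenesis. No hydroxyl directing group is used; the catalyst alone sets C8.
- 7 ⇒ 3 + 6: Suzuki–Miyaura coupling of an aryl bromide with a 2-borylallyl acetate forms the aryl–C8 bond.
- 3 ⇒ 1 by acid reduction and double isobutyrylation; 6 ⇒ 4 by α-selective protoboration and acetylation.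
- Ring order: the benzene ring is purchased; the oxirane is formed in the final step.

**Assumption:** the (S,S)-iron catalyst/L-amino acid pair written in step 5 is taken to be the pair that converts α-methylstyrene into (S)-2-methyl-2-phenyloxirane, the spatial analogue of 8 (CH2OAc in place of CH3). I could not confirm this sense from memory, so it is checked in a calibration run, and the mirror-image pair is used if it is reversed.

**Step 1**
Reactants: 1 4-bromo-3-hydroxybenzoic acid
Product: 2 2-bromo-5-(hydroxymethyl)phenol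
Conditions: BH3·THF (3 equiv), THF, 0 °C → rt; MeOH, then aq. work-up
Reagents that add atoms: none
Why: Chemoselective borane reduction of a carboxylic acid (via the acyloxyborane) to the benzylic alcohol leaves the aryl bromide untouched; no stereocentre.

**Step 2**
Reactants: 2 2-bromo-5-(hydroxymethyl)phenol
Product: 3 4-bromo-3-(isobutyryloxy)benzyl isobutyrate
Conditions: (i-PrCO)2O (2.5 equiv), Et3N, DMAP (cat.), CH2Cl2, 0 °C → rt
Reagents that add atoms: isobutyric anhydride CC(C)C(=O)OC(=O)C(C)C
Why: DMAP-catalysed acylation esterifies the phenol and the primary benzylic alcohol in one operation, since both carry the same acyl group in the target; no stereocentre.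

**Step 3**
Reactants: 4 propargyl alcohol
Product: 6 2-(pinacolboryl)allyl acetate, via 2-(pinacolboryl)prop-2-en-1-ol 5 (not isolated)
Conditions: B2pin2 (1.05 equiv), (SIMes)CuCl (3 mol %), NaOt-Bu (6 mol %), MeOH (2 equiv), THF, −50 → 22 °C; evaporate; then Ac2O, pyridine, DMAP (cat.), CH2Cl2, 0 °C
Reagents that add atoms: bis(pinacolato)diboron CC1(C)OB(OC1(C)C)B1OC(C)(C)C(C)(C)O1; acetic anhydride CC(=O)OC(C)=O
Why: NHC–copper-catalysed protoboration (syn-borylcupration, then protonation) with an N-aryl carbene puts boron on the internal carbon of the propargylic alkyne, and acetylation of the crude alcohol gives the allylic acetate; no stereocentre.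

**Step 4**
Reactants: 3 4-bromo-3-(isobutyryloxy)benzyl isobutyrate; 6 2-(pinacolboryl)allyl acetate (1.4 equiv)
Product: 7 2-{2-(isobutyryloxy)-4-[(isobutyryloxy)methyl]phenyl}allyl acetate
Conditions: Pd(dppf)Cl2·CH2Cl2 (5 mol %), CsF (3 equiv), anhydrous 1,4-dioxane, 70 °C
Reagents that add atoms: none
Why: Suzuki–Miyaura coupling under water-free fluoride activation spares the aryl ester and the acetate, and reversible ionisation of the symmetrical 2-substituted allyl acetate is degenerate; no stereocentre.

**Step 5**
Reactants: 7 2-{2-(isobutyryloxy)-4-[(isobutyryloxy)methyl]phenyl}allyl acetate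
Product: 8 (S)-{2-[2-(isobutyryloxy)-4-[(isobutyryloxy)methyl]phenyl]oxiran-2-yl}methyl acetate (target)
Conditions: (S,S)-[Fe(OTf)2(Me2N-PDP)] (2 mol %), N-(1,8-naphthaloyl)-L-isoleucine (3 mol %), 30% aq. H2O2 (2 equiv, syringe pump, 30 min), MeCN, −30 °C; NaHCO3/Na2S2O3 quench; Et3N-buffered silica
Reagents that add atoms: hydrogen peroxide OO
Why: Proposed new method: this extends the bio-inspired non-heme iron/H2O2/carboxylic acid asymmetric epoxidation of α-alkylstyrenes (closest known reaction type) to an α-(acetoxymethyl)styrene with an ortho-acyloxy group; the amino acid co-ligand promotes heterolytic O–O cleavage of Fe(III)–OOH to an electrophilic Fe(V)(O)(carboxylate) that transfers oxygen in a concerted way to one face of the 1,1-disubstituted olefin, the chiral bipyrrolidine/amino acid cleft telling aryl from CH2OAc, which sets C8 as S; the esters are inert at −30 °C, the deactivated benzylic C–H bonds react far more slowly than the olefin, and water is the only co-product.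

**Compound list**
1 | 4-bromo-3-hydroxybenzoic acid | OC(=O)c1ccc(Br)c(O)c1 | starting material
2 | 2-bromo-5-(hydroxymethyl)phenol | OCc1ccc(Br)c(O)c1 | intermediate
3 | 4-bromo-3-(isobutyryloxy)benzyl isobutyrate | CC(C)C(=O)OCc1ccc(Br)c(OC(=O)C(C)C)c1 | intermediate
4 | propargyl alcohol (prop-2-yn-1-ol) | C#CCO | starting material
5 | 2-(4,4,5,5-tetramethyl-1,3,2-dioxaborolan-2-yl)prop-2-en-1-ol | C=C(CO)B1OC(C)(C)C(C)(C)O1 | intermediate
6 | 2-(4,4,5,5-tetramethyl-1,3,2-dioxaborolan-2-yl)prop-2-en-1-yl acetate | CC(=O)OCC(=C)B1OC(C)(C)C(C)(C)O1 | intermediate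
7 | 2-{2-(isobutyryloxy)-4-[(isobutyryloxy)methyl]phenyl}prop-2-en-1-yl acetate (achiral) | CC(=O)OCC(=C)c1ccc(COC(=O)C(C)C)cc1OC(=O)C(C)C | intermediate
8 | (S)-{2-[2-(isobutyryloxy)-4-[(isobutyryloxy)methyl]phenyl]oxiran-2-yl}methyl acetate | CC(=O)OC[C@]1(c2ccc(COC(=O)C(C)C)cc2OC(=O)C(C)C)CO1 | target

**Totals:** 5 steps; longest linear sequence 4 steps (1 → 2 → 3 → 7 → 8).

**Three steps most likely to fail**

Step 5 (enantioselectivity and facial sense on an ortho-substituted, acetoxymethyl-bearing styrene; acid-sensitivity of the tertiary benzylic epoxide). The fallback sets out from 3 and returns at 8, using a hydroxyl-directed epoxidation instead. Compound 3 is coupled under the step-4 conditions with the free alcohol 5, here isolated after the first stage of step 3, to give 2-{2-(isobutyryloxy)-4-[(isobutyryloxy)methyl]phenyl}prop-2-en-1-ol F1. Sharpless–Katsuki epoxidation (Ti(Oi-Pr)4 10 mol %, D-(−)-diisopropyl tartrate 12 mol %, t-BuOOH, 4 Å sieves, CH2Cl2, −20 °C) then gives (R)-{2-[2-(isobutyryloxy)-4-[(isobutyryloxy)methyl]phenyl]oxiran-2-yl}methanol F2. D-(−)-tartrate is chosen by analogy with (R)-glycidol and (R)-2-methylglycidol formation. Ac2O/pyridine at 0 °C gives 8; the descriptor changes from R to S only through CIP priorities. The cost is that a free allylic hydroxyl sits beside the aryl ester, so F1 and F2 must be kept cold and base-free to avoid acyl transfer.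

Step 4 (loss of boronate 6 by fluoride-induced elimination or π-allyl side reactions; cleavage of the aryl ester followed by cyclisation to a benzofuran). The fallback sets out from 3 and returns at 7, adding the C10 oxygen after the C–C bond is made. Compound 3 is coupled with commercial isopropenylboronic acid pinacol ester (Pd(dppf)Cl2, CsF, dioxane, 70 °C) to give 5-[(isobutyryloxy)methyl]-2-(prop-1-en-2-yl)phenyl isobutyrate F3. Allylic bromination (NBS, cat. TsOH, THF, reflux) gives 2-(3-bromoprop-1-en-2-yl)-5-[(isobutyryloxy)methyl]phenyl isobutyrate F4. Displacement with KOAc in DMF at rt gives 7.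

Step 3 (α/β regioselectivity of the protoboration and stability of the 2-boryl allylic alcohol during telescoped acetylation). The fallback sets out from 3 and returns at 7, with the coupling polarity reversed so that no vinylboronate is needed. Miyaura borylation of 3 (B2pin2, Pd(dppf)Cl2, KOAc, dioxane, 85 °C) gives 5-[(isobutyryloxy)methyl]-2-(4,4,5,5-tetramethyl-1,3,2-dioxaborolan-2-yl)phenyl isobutyrate F5. Commercial 2,3-dibromopropene and KOAc (DMF, rt) give 2-bromoallyl acetate F6. Suzuki coupling of the two (Pd(PPh3)4, CsF, dioxane, 70 °C) gives 7.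

**Further compounds**
F1 | step 5 | 2-{2-(isobutyryloxy)-4-[(isobutyryloxy)methyl]phenyl}prop-2-en-1-ol | OCC(=C)c1ccc(COC(=O)C(C)C)cc1OC(=O)C(C)C
F2 | step 5 | (R)-{2-[2-(isobutyryloxy)-4-[(isobutyryloxy)methyl]phenyl]oxiran-2-yl}methanol | OC[C@]1(c2ccc(COC(=O)C(C)C)cc2OC(=O)C(C)C)CO1
F3 | step 4 | 5-[(isobutyryloxy)methyl]-2-(prop-1-en-2-yl)phenyl isobutyrate | CC(=C)c1ccc(COC(=O)C(C)C)cc1OC(=O)C(C)C
F4 | step 4 | 2-(3-bromoprop-1-en-2-yl)-5-[(isobutyryloxy)methyl]phenyl isobutyrate | BrCC(=C)c1ccc(COC(=O)C(C)C)cc1OC(=O)C(C)C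
F5 | step 3 | 5-[(isobutyryloxy)methyl]-2-(4,4,5,5-tetramethyl-1,3,2-dioxaborolan-2-yl)phenyl isobutyrate | CC(C)C(=O)OCc1ccc(B2OC(C)(C)C(C)(C)O2)c(OC(=O)C(C)C)c1
F6 | step 3 | 2-bromoallyl acetate | CC(=O)OCC(Br)=C
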